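**Plan**

1. Retrosynthesis: after the silyl ether on the distal phenol, the pyran is cut at C3–C4 and O1–C2 in one operation. This works because pyran C4 is bonded to arene carbon C4a, which lies ortho to the O1-bearing C8a, so C4 can be an aryl formyl carbon while C3 and C2 with both methyls come from an isobutenylboron nucleophile.
2. The resulting salicylaldehyde is cut at the formyl–arene bond, the prenyl–arene bond and the ArCH2–CH2Ar bond, leading back to methyl orsellinate, prenyl bromide and a 4-silyloxybenzyl bromide made from 4-hydroxybenzaldehyde.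
3. Forward: the arylethyl chain is joined first by lateral benzylation of the protected orsellinate. After unmasking, prenyl goes to the carbon between the two phenols and formyl to the last free ring carbon. The pyran, the only ring made, closes in step 9, and desilylation gives the target.
4. The target has no stereocentre; its only stereo element, the cis C3=C4 alkene, is fixed by the six-membered ring.

Key step: step 9

Remark: intermediates are named as benzoates with the ester carbon as C1; benzoate C1, C2, C3, C4, C5, C6 become chromene C6, C7, C8, C8a, C4a, C5.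

**Route**

Step 1
Reactants: 1 4-hydroxybenzaldehyde
Product: 2 4-(triisopropylsilyloxy)benzaldehyde
Conditions: TIPSCl, imidazole, DMF, 23 °C
Reagents that add atoms: triisopropylsilyl chloride, CC(C)[Si](Cl)(C(C)C)C(C)C
Why: Imidazole-promoted silyl ether formation on the phenol leaves the aldehyde untouched and installs a bulky aryl silyl ether that should survive lithium amide, methanolic acid, sodium hydride and warm amine in later steps.

Step 2
Reactants: 2 4-(triisopropylsilyloxy)benzaldehyde
Product: 3 [4-(triisopropylsilyloxy)phenyl]methanol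
Conditions: NaBH4, MeOH, 0 °C
Reagents that add atoms: none
Why: Borohydride reduction of the aromatic aldehyde to the benzylic alcohol is fast at 0 °C and should not disturb the hindered aryl silyl ether.

Step 3
Reactants: 3 [4-(triisopropylsilyloxy)phenyl]methanol
Product: 4 4-(triisopropylsilyloxy)benzyl bromide
Conditions: CBr4, PPh3, CH2Cl2, 0 °C
Reagents that add atoms: carbon tetrabromide, BrC(Br)(Br)Br
Why: The Appel reaction converts the primary benzylic alcohol to the bromide under neutral conditions that spare the silyl ether; the electron-rich bromide is to be used without storage.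

Step 4
Reactants: 5 methyl 2,4-dihydroxy-6-methylbenzoate (methyl orsellinate)
Product: 6 methyl 2,4-bis(methoxymethoxy)-6-methylbenzoate
Conditions: NaH, MOMCl, DMF, 0 → 23 °C
Reagents that add atoms: chloromethyl methyl ether, COCCl
Why: Williamson-type O-alkylation of both sodium phenoxides (the hydrogen-bonded C2 hydroxyl needs full deprotonation) masks the acidic protons as acetals ahead of the lateral metalation.

Step 5
Reactants: 6 methyl 2,4-bis(methoxymethoxy)-6-methylbenzoate; 4 4-(triisopropylsilyloxy)benzyl bromide
Product: 8 methyl 2,4-bis(methoxymethoxy)-6-{2-[4-(triisopropylsilyloxy)phenyl]ethyl}benzoate, via lateral benzyllithium 7 (not isolated)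
Conditions: LiN(i-Pr)2, THF, −78 °C; then 4, −78 → −40 °C
Reagents that add atoms: none
Why: Lateral lithiation of the ortho-toluate gives a benzylic anion stabilised as an ester dienolate, and its SN2 benzylation forms the CH2–CH2 bond of the bibenzyl, low temperature holding back self-condensation of the toluate anion.

Step 6
Reactants: 8 methyl 2,4-bis(methoxymethoxy)-6-{2-[4-(triisopropylsilyloxy)phenyl]ethyl}benzoate
Product: 9 methyl 2,4-dihydroxy-6-{2-[4-(triisopropylsilyloxy)phenyl]ethyl}benzoate
Conditions: HCl (1 M in MeOH), 23 → 40 °C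
Reagents that add atoms: none
Why: Acid-catalysed acetal exchange with methanol removes both methoxymethyl groups, the aryl triisopropylsilyl ether being stable to dilute methanolic acid and ester exchange with methanol being degenerate.

Step 7
Reactants: 9 methyl 2,4-dihydroxy-6-{2-[4-(triisopropylsilyloxy)phenyl]ethyl}benzoate; 10 1-bromo-3-methylbut-2-ene (prenyl bromide)
Product: 11 methyl 2,4-dihydroxy-3-(3-methylbut-2-enyl)-6-{2-[4-(triisopropylsilyloxy)phenyl]ethyl}benzoate
Conditions: NaH (1.1 equiv), toluene, 0 → 23 °C; then 10, 23 → 50 °C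
Reagents that add atoms: none
Why: Ortho C-alkylation of the sodium phenoxide as a tight ion pair in a non-polar solvent should place the prenyl group at C3, the carbon flanked by both oxygens and the less hindered of the two open ring positions.

Step 8
Reactants: 11 methyl 2,4-dihydroxy-3-(3-methylbut-2-enyl)-6-{2-[4-(triisopropylsilyloxy)phenyl]ethyl}benzoate
Product: 13 methyl 5-formyl-2,4-dihydroxy-3-(3-methylbut-2-enyl)-6-{2-[4-(triisopropylsilyloxy)phenyl]ethyl}benzoate, via C5 hydroxymethyl magnesium alkoxide 12 (not isolated)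
Conditions: MgCl2, Et3N, (CH2O)n, MeCN, reflux
Reagents that add atoms: paraformaldehyde (as formaldehyde), C=O
Why: In this magnesium-phenoxide-directed ortho-formylation (Casnati–Skattebøl reaction) formaldehyde is delivered from the C4 magnesium phenoxide to C5, the only unsubstituted ring carbon, and the benzylic alkoxide 12 is then oxidised by a second formaldehyde through Oppenauer-type hydride transfer.

Step 9
Reactants: 13 methyl 5-formyl-2,4-dihydroxy-3-(3-methylbut-2-enyl)-6-{2-[4-(triisopropylsilyloxy)phenyl]ethyl}benzoate; 14 (2-methylprop-1-en-1-yl)boronic acid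
Product: 17 methyl 7-hydroxy-2,2-dimethyl-8-(3-methylbut-2-enyl)-5-{2-[4-(triisopropylsilyloxy)phenyl]ethyl}-2H-chromene-6-carboxylate, via allylic dibenzylamine 15 (not isolated), via vinyl ortho-quinone methide 16 (not isolated)
Conditions: 14 (2 equiv), Bn2NH (0.4 equiv), 1,4-dioxane, 90 °C
Reagents that add atoms: none
Why: Dibenzylamine condenses with the hindered C5 formyl group to an iminium ion, boronic acid 14 is bound as a tetracoordinate boronate on the neighbouring C4 phenoxide (the future O1), and the isobutenyl group migrates from boron to the iminium carbon within this assembly to form the C3–C4 bond of allylic amine 15. Phenoxide-assisted loss of dibenzylamine from 15 gives the (Z)-vinyl ortho-quinone methide 16, whose 1-oxatriene closes by thermal disrotatory oxa-6π electrocyclisation to form the O1–C2 bond and the pyran ring, returning the amine to the cycle. The closest known reaction type is the amine-promoted Petasis borono-Mannich condensation of salicylaldehydes with alkenylboronic acids to 2H-chromenes. No stereocentre remains, because the carbinamine centre of 15 is racemic and is erased on ionisation and C2 carries two identical methyl groups. The step needs closure on the benzoate C4 oxygen and not the C2 oxygen, which is secured because only the C4 hydroxyl is ortho to the formyl carbon while the C2 hydroxyl is held in the hydrogen bond to the ester; the prenyl alkene, the ester and the silyl ether are not engaged by boronate or amine.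

Step 10
Reactants: 17 methyl 7-hydroxy-2,2-dimethyl-8-(3-methylbut-2-enyl)-5-{2-[4-(triisopropylsilyloxy)phenyl]ethyl}-2H-chromene-6-carboxylate
Product: 18 methyl 7-hydroxy-5-[2-(4-hydroxyphenyl)ethyl]-2,2-dimethyl-8-(3-methylbut-2-enyl)-2H-chromene-6-carboxylate (CNP0133674.0)
Conditions: Bu4NF, AcOH, THF, 0 → 23 °C
Reagents that add atoms: none
Why: Fluoride-induced cleavage of the aryl silyl ether, buffered with acetic acid, should free the distal phenol without touching the ester, the chromene alkene or the prenyl group.

**Compound list**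

1 | 4-hydroxybenzaldehyde | O=Cc1ccc(O)cc1 | starting material
2 | 4-(triisopropylsilyloxy)benzaldehyde | O=Cc1ccc(O[Si](C(C)C)(C(C)C)C(C)C)cc1 | intermediate
3 | [4-(triisopropylsilyloxy)phenyl]methanol | OCc1ccc(O[Si](C(C)C)(C(C)C)C(C)C)cc1 | intermediate
4 | 4-(triisopropylsilyloxy)benzyl bromide | BrCc1ccc(O[Si](C(C)C)(C(C)C)C(C)C)cc1 | intermediate
5 | methyl 2,4-dihydroxy-6-methylbenzoate (methyl orsellinate) | COC(=O)c1c(C)cc(O)cc1O | starting material
6 | methyl 2,4-bis(methoxymethoxy)-6-methylbenzoate | COC(=O)c1c(C)cc(OCOC)cc1OCOC | intermediate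
7 | {[2-(methoxycarbonyl)-3,5-bis(methoxymethoxy)phenyl]methyl}lithium (not isolated) | COC(=O)c1c(C[Li])cc(OCOC)cc1OCOC | intermediate
8 | methyl 2,4-bis(methoxymethoxy)-6-{2-[4-(triisopropylsilyloxy)phenyl]ethyl}benzoate | COC(=O)c1c(CCc2ccc(O[Si](C(C)C)(C(C)C)C(C)C)cc2)cc(OCOC)cc1OCOC | intermediate
9 | methyl 2,4-dihydroxy-6-{2-[4-(triisopropylsilyloxy)phenyl]ethyl}benzoate | COC(=O)c1c(CCc2ccc(O[Si](C(C)C)(C(C)C)C(C)C)cc2)cc(O)cc1O | intermediate
10 | 1-bromo-3-methylbut-2-ene (prenyl bromide) | CC(C)=CCBr | starting material
11 | methyl 2,4-dihydroxy-3-(3-methylbut-2-enyl)-6-{2-[4-(triisopropylsilyloxy)phenyl]ethyl}benzoate | COC(=O)c1c(O)c(CC=C(C)C)c(O)cc1CCc1ccc(O[Si](C(C)C)(C(C)C)C(C)C)cc1 | intermediate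
12 | methyl 2,4-dihydroxy-5-(hydroxymethyl)-3-(3-methylbut-2-enyl)-6-{2-[4-(triisopropylsilyloxy)phenyl]ethyl}benzoate, present as its magnesium alkoxide (not isolated) | COC(=O)c1c(O)c(CC=C(C)C)c(O)c(CO)c1CCc1ccc(O[Si](C(C)C)(C(C)C)C(C)C)cc1 | intermediate
13 | methyl 5-formyl-2,4-dihydroxy-3-(3-methylbut-2-enyl)-6-{2-[4-(triisopropylsilyloxy)phenyl]ethyl}benzoate | COC(=O)c1c(O)c(CC=C(C)C)c(O)c(C=O)c1CCc1ccc(O[Si](C(C)C)(C(C)C)C(C)C)cc1 | intermediate
14 | (2-methylprop-1-en-1-yl)boronic acid | CC(C)=CB(O)O | starting material
15 | methyl 5-[1-(dibenzylamino)-3-methylbut-2-enyl]-2,4-dihydroxy-3-(3-methylbut-2-enyl)-6-{2-[4-(triisopropylsilyloxy)phenyl]ethyl}benzoate, racemic (not isolated) | COC(=O)c1c(O)c(CC=C(C)C)c(O)c(C(C=C(C)C)N(Cc2ccccc2)Cc2ccccc2)c1CCc1ccc(O[Si](C(C)C)(C(C)C)C(C)C)cc1 | intermediate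
16 | methyl (5Z)-2-hydroxy-5-(3-methylbut-2-enylidene)-3-(3-methylbut-2-enyl)-4-oxo-6-{2-[4-(triisopropylsilyloxy)phenyl]ethyl}cyclohexa-2,6-diene-1-carboxylate (not isolated) | COC(=O)C1=C(CCc2ccc(O[Si](C(C)C)(C(C)C)C(C)C)cc2)/C(=C/C=C(C)C)C(=O)C(CC=C(C)C)=C1O | intermediate
17 | methyl 7-hydroxy-2,2-dimethyl-8-(3-methylbut-2-enyl)-5-{2-[4-(triisopropylsilyloxy)phenyl]ethyl}-2H-chromene-6-carboxylate | COC(=O)c1c(O)c(CC=C(C)C)c2OC(C)(C)C=Cc2c1CCc1ccc(O[Si](C(C)C)(C(C)C)C(C)C)cc1 | intermediate
18 | methyl 7-hydroxy-5-[2-(4-hydroxyphenyl)ethyl]-2,2-dimethyl-8-(3-methylbut-2-enyl)-2H-chromene-6-carboxylate (CNP0133674.0) | COC(=O)c1c(O)c(CC=C(C)C)c2c(c1CCc1ccc(O)cc1)C=CC(C)(C)O2 | target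

**Totals**

Total step count: 10.
Longest linear sequence: 9 steps (steps 1–3 and 5–10, from 4-hydroxybenzaldehyde 1); 7 steps from methyl orsellinate 5.

**Three steps most likely to fail**

1. Step 7 (C-prenylation). The phenoxide alkylation may partition between carbon and oxygen, may attack C5 as well as C3, and may run on to a doubly prenylated product. Fallback, from 9 back to 11: the non-chelated C4 hydroxyl would be allylated selectively (allyl bromide, K2CO3, acetone) to give methyl 2-hydroxy-4-(prop-2-enyloxy)-6-{2-[4-(triisopropylsilyloxy)phenyl]ethyl}benzoate F1. The remaining chelated C2 phenoxide (NaH, toluene, then 10) has only one free ortho carbon, C3, and should give methyl 2-hydroxy-3-(3-methylbut-2-enyl)-4-(prop-2-enyloxy)-6-{2-[4-(triisopropylsilyloxy)phenyl]ethyl}benzoate F2. Tsuji–Trost-type allyl transfer to morpholine with Pd(PPh3)4 (zerovalent palladium) in THF would then remove the allyl ether under neutral conditions and return to 11.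

2. Step 9 (chromene annulation). Iminium formation may be slow at the doubly ortho-substituted formyl group, and the alkenylboronic acid may protodeboronate before its alkenyl group is transferred. Fallback, from 11 to 17, which also bypasses step 8: the polarity is reversed to the conventional one by heating 11 with 3-methylbut-2-enal in pyridine at about 120 °C. Aldol-type attack of C5 on the enal carbonyl would give methyl 2,4-dihydroxy-5-(1-hydroxy-3-methylbut-2-enyl)-3-(3-methylbut-2-enyl)-6-{2-[4-(triisopropylsilyloxy)phenyl]ethyl}benzoate F3 (racemic, not isolated), which dehydrates to the same quinone methide 16 and closes to 17. Regiochemistry again rests on C5 being the only free ring carbon.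

3. Step 8 (formylation). Magnesium may be held in the salicylate chelate at the C2 oxygen instead of on the C4 oxygen, and delivery of formaldehyde to the hindered C5 may be slow enough for diarylmethane condensation to compete. Fallback, from 11 to 13: an untemplated electrophilic substitution (Vilsmeier–Haack formylation) with preformed (chloromethylene)dimethyliminium chloride in MeCN at 0 °C would attack C5, ortho to the C4 hydroxyl and para to the C2 hydroxyl. This would give {[2,4-dihydroxy-5-(methoxycarbonyl)-3-(3-methylbut-2-enyl)-6-{2-[4-(triisopropylsilyloxy)phenyl]ethyl}phenyl]methylidene}dimethylammonium chloride F4, which aqueous NaOAc would hydrolyse to 13.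

**Further compounds**

F1 | step 7 | methyl 2-hydroxy-4-(prop-2-enyloxy)-6-{2-[4-(triisopropylsilyloxy)phenyl]ethyl}benzoate | COC(=O)c1c(CCc2ccc(O[Si](C(C)C)(C(C)C)C(C)C)cc2)cc(OCC=C)cc1O
F2 | step 7 | methyl 2-hydroxy-3-(3-methylbut-2-enyl)-4-(prop-2-enyloxy)-6-{2-[4-(triisopropylsilyloxy)phenyl]ethyl}benzoate | COC(=O)c1c(O)c(CC=C(C)C)c(OCC=C)cc1CCc1ccc(O[Si](C(C)C)(C(C)C)C(C)C)cc1
F3 | step 9 | methyl 2,4-dihydroxy-5-(1-hydroxy-3-methylbut-2-enyl)-3-(3-methylbut-2-enyl)-6-{2-[4-(triisopropylsilyloxy)phenyl]ethyl}benzoate (racemic) | COC(=O)c1c(O)c(CC=C(C)C)c(O)c(C(O)C=C(C)C)c1CCc1ccc(O[Si](C(C)C)(C(C)C)C(C)C)cc1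
F4 | step 8 | {[2,4-dihydroxy-5-(methoxycarbonyl)-3-(3-methylbut-2-enyl)-6-{2-[4-(triisopropylsilyloxy)phenyl]ethyl}phenyl]methylidene}dimethylammonium chloride | COC(=O)c1c(O)c(CC=C(C)C)c(O)c(C=[N+](C)C)c1CCc1ccc(O[Si](C(C)C)(C(C)C)C(C)C)cc1.[Cl-]
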